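**Plan**

- The last disconnection removes two N-Boc groups. Before that, all four C(carbonyl)–C(alkene) bonds of the quinone are cut in one operation.
- Enabling feature: the quinone ring consists of two C(indol-3-yl)=C(OMe) pairs alternating with two C=O carbons, which is two indolyl methoxyalkynes plus two CO.
- The ynol ether is cut at the indole C3–C(sp) bond (Negishi coupling of a 3-iodoindole with methoxyethynylzinc) and at the C2–C(quaternary) bond (reverse prenylation of 3-chloroindole with a prenylborane).
- Forward: indole (both indole rings are bought), then C2 side chain, C3 iodide, N-Boc and C3 alkyne. The only ring formed, the six-membered quinone, arises in the iron-mediated carbonylative dimerisation, and Boc removal ends the route.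
- Stereochemistry: the target has no stereocentre and no stereogenic double bond, so nothing has to be controlled.

Key step: step 7

Assumption: CO gas is taken to exchange with the CO ligands of Fe(CO)5 under irradiation, so the two ring carbonyls are counted as coming from the CO atmosphere.

**Route**

Step 1
Reactants: 1 3-methylbuta-1,2-diene; 2 9-borabicyclo[3.3.1]nonane (9-BBN)
Product: 3 9-(3-methylbut-2-en-1-yl)-9-borabicyclo[3.3.1]nonane (prenyl-9-BBN)
Conditions: THF, 0 °C → rt; solution used directly
Reagents that add atoms: none
Why: Hydroboration of an allene: the B–H bond of 9-BBN adds across the unsubstituted terminal C=C of the 1,1-dimethylallene with boron on the CH2 carbon, which gives the prenylborane without any by-product.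

Step 2
Reactants: 4 indole
Product: 5 3-chloro-1H-indole
Conditions: NCS, DMF, 0 °C → rt; used at once
Reagents that add atoms: N-chlorosuccinimide, O=C1CCC(=O)N1Cl
Why: Electrophilic aromatic substitution: NCS chlorinates indole at C3, its most nucleophilic position, under neutral conditions that leave the product intact for immediate use.

Step 3
Reactants: 5 3-chloro-1H-indole; 3 prenyl-9-BBN
Product: 6 2-(2-methylbut-3-en-2-yl)-1H-indole
Conditions: Et3N, THF, −78 °C → rt; aq. NaHCO3 work-up
Reagents that add atoms: none
Why: Allylboration of a chloroindolenine (reverse prenylation): the 3H-tautomer of 5 binds boron at nitrogen, the prenyl group is passed to C2 through a six-membered transition state with allylic transposition so that its tertiary carbon forms the new bond, and Et3N-assisted loss of HCl restores the indole.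

Step 4
Reactants: 6 2-(2-methylbut-3-en-2-yl)-1H-indole
Product: 7 3-iodo-2-(2-methylbut-3-en-2-yl)-1H-indole
Conditions: I2, KOH, DMF, 0 °C → rt, dark; used at once
Reagents that add atoms: iodine, II
Why: Electrophilic iodination of the indolyl anion at C3, the only free ring position of high nucleophilicity, is far faster than any reaction of iodine with the isolated vinyl group.

Step 5
Reactants: 7 3-iodo-2-(2-methylbut-3-en-2-yl)-1H-indole
Product: 8 tert-butyl 3-iodo-2-(2-methylbut-3-en-2-yl)indole-1-carboxylate
Conditions: Boc2O, DMAP (cat.), MeCN, rt → 40 °C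
Reagents that add atoms: di-tert-butyl dicarbonate, CC(C)(C)OC(=O)OC(=O)OC(C)(C)C
Why: DMAP-catalysed N-acylation with Boc2O, a reaction known to succeed on indoles that carry a quaternary carbon at C2, stabilises the iodide and lowers the donor strength of the indole for the later steps.

Step 6
Reactants: 9 2-chloro-1,1-dimethoxyethane (chloroacetaldehyde dimethyl acetal); 8 tert-butyl 3-iodo-2-(2-methylbut-3-en-2-yl)indole-1-carboxylate
Product: 12 tert-butyl 3-(methoxyethynyl)-2-(2-methylbut-3-en-2-yl)indole-1-carboxylate, via lithium methoxyacetylide 10 (not isolated), via (methoxyethynyl)zinc chloride 11 (not isolated)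
Conditions: 9, LiNEt2 (3 equiv), THF, 0 °C; ZnCl2, THF, 0 °C; then 8, Pd(PPh3)4 (5 mol %), THF, rt → 45 °C; chromatography on Et3N-deactivated silica
Reagents that add atoms: none
Why: LiNEt2 eliminates methanol and then HCl from 9 and deprotonates the methoxyethyne so formed, ZnCl2 turns the acetylide 10 into the zinc reagent 11, and a Negishi coupling catalysed by Pd(PPh3)4 (zerovalent palladium) joins it to C3, transmetalation of the small alkynylzinc outrunning any Heck-type reaction of the arylpalladium species with the neighbouring vinyl group.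

Step 7
Reactants: 12 tert-butyl 3-(methoxyethynyl)-2-(2-methylbut-3-en-2-yl)indole-1-carboxylate (two molecules); 13 carbon monoxide (two molecules)
Product: 15 di-tert-butyl 3,3'-(2,5-dimethoxy-3,6-dioxocyclohexa-1,4-diene-1,4-diyl)bis[2-(2-methylbut-3-en-2-yl)indole-1-carboxylate], via tricarbonyl(η4-quinone)iron complex 14 (not isolated)
Conditions: Fe(CO)5 (1.2 equiv per quinone), CO (1 atm), toluene (0.5 M), hν (405 nm), 20 °C; then FeCl3·6H2O, MeCN, 0 °C, short contact
Reagents that add atoms: pentacarbonyliron Fe(CO)5, [Fe].[C-]#[O+].[C-]#[O+].[C-]#[O+].[C-]#[O+].[C-]#[O+] (its CO ligands exchange with 13 and are the immediate source of the two ring carbonyls)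
Why: Proposed new method: light strips one CO from Fe(CO)5, the Fe(CO)4 fragment binds one molecule of 12 and two CO insertions give a transient maleoyl–Fe(CO)3 metallacycle (a ferracyclopentenedione), into one acyl–iron bond of which a second molecule of 12 inserts before C–C reductive elimination delivers the quinone as its Fe(CO)3 complex 14, which FeCl3 oxidises off the metal. The closest known reactions are the light-driven formation of quinone–Fe(CO)3 complexes from dialkylalkynes and Fe(CO)5 and the quinone synthesis from phthaloyl–Fe(CO)4 or maleoyl–CoCl(PPh3)2 metallacycles and alkynes, neither of which has been shown for ynol ethers or with control of the mutual orientation of two unsymmetrical alkynes. The single new ring, the six-membered quinone, closes by reductive elimination from a seven-membered ferracycle after a formal [2+2+1+1] assembly, so that all four C(carbonyl)–C(alkene) bonds are made at iron; no stereocentre is formed. The step needs head-to-tail orientation: in the metallacycle the acyl bonded to the methoxy-bearing carbon is cross-conjugated and ketone-like whereas the acyl bonded to the indolyl-bearing carbon is a vinylogous ester, so the nucleophilic indolyl-bearing carbon of the second ynol ether should bond to the former while iron takes the methoxy-bearing carbon, which leads to the 2,5-diindolyl-3,6-dimethoxy pattern. The N-Boc groups damp the donor strength of the indoles so that the methoxy group sets the alkyne polarity, the methyl ether has no β-hydrogen for retro-ene loss to a ketene, the CO atmosphere holds the acyl–iron intermediates against decarbonylation towards cyclopentadienone products, and the vinyl groups have no allylic hydrogen for iron-hydride isomerisation and bind iron only reversibly.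

Step 8
Reactants: 15 di-tert-butyl 3,3'-(2,5-dimethoxy-3,6-dioxocyclohexa-1,4-diene-1,4-diyl)bis[2-(2-methylbut-3-en-2-yl)indole-1-carboxylate]
Product: 16 2,5-dimethoxy-3,6-bis[2-(2-methylbut-3-en-2-yl)-1H-indol-3-yl]cyclohexa-2,5-diene-1,4-dione
Conditions: K2CO3, dry MeOH/THF, 40 °C, argon
Reagents that add atoms: none
Why: Carbonate-catalysed methanolysis of the N-acylindole carbamates (addition–elimination at the Boc carbonyl with the indolide as leaving group) frees both N–H groups, while methoxide exchange at the two vinylogous ester carbons of the quinone only regenerates the same compound.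

**Compound list**

1 | 3-methylbuta-1,2-diene | CC(C)=C=C | starting material
2 | 9-borabicyclo[3.3.1]nonane (9-BBN) | B1C2CCCC1CCC2 | starting material
3 | 9-(3-methylbut-2-en-1-yl)-9-borabicyclo[3.3.1]nonane | CC(C)=CCB1C2CCCC1CCC2 | intermediate
4 | indole | c1ccc2[nH]ccc2c1 | starting material
5 | 3-chloro-1H-indole | Clc1c[nH]c2ccccc12 | intermediate
6 | 2-(2-methylbut-3-en-2-yl)-1H-indole | C=CC(C)(C)c1cc2ccccc2[nH]1 | intermediate
7 | 3-iodo-2-(2-methylbut-3-en-2-yl)-1H-indole | C=CC(C)(C)c1[nH]c2ccccc2c1I | intermediate
8 | tert-butyl 3-iodo-2-(2-methylbut-3-en-2-yl)indole-1-carboxylate | C=CC(C)(C)c1c(I)c2ccccc2n1C(=O)OC(C)(C)C | intermediate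
9 | 2-chloro-1,1-dimethoxyethane | COC(CCl)OC | starting material
10 | lithium methoxyacetylide | [Li]C#COC | intermediate
11 | (methoxyethynyl)zinc chloride | COC#C[Zn]Cl | intermediate
12 | tert-butyl 3-(methoxyethynyl)-2-(2-methylbut-3-en-2-yl)indole-1-carboxylate | COC#Cc1c(C(C)(C)C=C)n(C(=O)OC(C)(C)C)c2ccccc12 | intermediate
13 | carbon monoxide | [C-]#[O+] | starting material
14 | tricarbonyl(η4-quinone)iron complex of 15 | C=CC(C)(C)c1n(C(=O)OC(C)(C)C)c2ccccc2c1C1=C(OC)C(=O)C(c2c(C(C)(C)C=C)n(C(=O)OC(C)(C)C)c3ccccc23)=C(OC)C1=O.[Fe].[C-]#[O+].[C-]#[O+].[C-]#[O+] | intermediate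
15 | di-tert-butyl 3,3'-(2,5-dimethoxy-3,6-dioxocyclohexa-1,4-diene-1,4-diyl)bis[2-(2-methylbut-3-en-2-yl)indole-1-carboxylate] | C=CC(C)(C)c1n(C(=O)OC(C)(C)C)c2ccccc2c1C1=C(OC)C(=O)C(c2c(C(C)(C)C=C)n(C(=O)OC(C)(C)C)c3ccccc23)=C(OC)C1=O | intermediate
16 | 2,5-dimethoxy-3,6-bis[2-(2-methylbut-3-en-2-yl)-1H-indol-3-yl]cyclohexa-2,5-diene-1,4-dione | C=CC(C)(C)c1[nH]c2ccccc2c1C1=C(OC)C(=O)C(c2c(C(C)(C)C=C)[nH]c3ccccc23)=C(OC)C1=O | target

**Count and risks**

Total step count: 8. Longest linear sequence: 7 steps (steps 2 to 8, from indole); step 1 prepares the prenylborane on a side branch.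

Steps most likely to fail:

1. Step 7. The second ynol ether may insert in the head-to-head sense. The acyl–iron intermediates may lose CO and close with a single carbonyl. The pendant vinyl group, which forms a 1,6-enyne with the alkyne, may be drawn into an intramolecular cyclocarbonylation. The ynol ether may oligomerise at the metal before two CO are taken up. The fallback uses known chemistry, gives up the carbonylative assembly, sets out from 6 and returns to the route at 16. Acid-promoted conjugate addition of 6 to 2,5-dichloro-1,4-benzoquinone (HCl, THF) followed by DDQ re-oxidation should give 2,5-dichloro-3-[2-(2-methylbut-3-en-2-yl)-1H-indol-3-yl]cyclohexa-2,5-diene-1,4-dione F1. A second addition of 6 under the same conditions and DDQ should give 2,5-dichloro-3,6-bis[2-(2-methylbut-3-en-2-yl)-1H-indol-3-yl]cyclohexa-2,5-diene-1,4-dione F2, the para-dichloro pattern of the quinone fixing the 2,5-diindolyl arrangement. NaOH in MeOH should replace both chlorides and give 2,5-dihydroxy-3,6-bis[2-(2-methylbut-3-en-2-yl)-1H-indol-3-yl]cyclohexa-2,5-diene-1,4-dione F3. O-Methylation of this vinylogous acid with trimethylsilyldiazomethane in MeOH/toluene should give 16.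

2. Step 6. Oxidative addition and transmetalation at the C3–I bond, which is flanked by the quaternary C2 substituent, may be slow enough for hydrodeiodination or a Heck-type closure onto the vinyl group to compete, and the ynol ether may hydrate during purification. The fallback builds the alkyne by elimination instead of cross-coupling, sets out from 6 and returns at 12. Friedel–Crafts acylation of 6 at C3 with methoxyacetyl chloride and Et2AlCl (CH2Cl2, 0 °C) should give 2-methoxy-1-[2-(2-methylbut-3-en-2-yl)-1H-indol-3-yl]ethan-1-one F4. Boc2O and DMAP should give tert-butyl 3-(methoxyacetyl)-2-(2-methylbut-3-en-2-yl)indole-1-carboxylate F5. LiN(SiMe3)2 and PhNTf2 (THF, −78 °C) should trap the chelated enolate as tert-butyl 3-[(Z)-2-methoxy-1-(trifluoromethylsulfonyloxy)ethenyl]-2-(2-methylbut-3-en-2-yl)indole-1-carboxylate F6. Anti-elimination of triflic acid with KOtBu (THF, −78 °C) should then give 12.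

3. Step 8. Methanolysis of the two hindered carbamates may be slow enough for base-induced degradation of the quinone to compete (exchange of methoxy for hydroxide by adventitious water, or conjugate additions). The fallback takes the quinone out of play by a change of oxidation level and removes Boc without base; it sets out from 15 and returns at 16. Reduction of 15 with Na2S2O4 (THF/H2O) should give di-tert-butyl 3,3'-(2,5-dihydroxy-3,6-dimethoxy-1,4-phenylene)bis[2-(2-methylbut-3-en-2-yl)indole-1-carboxylate] F7. Thermolysis of both carbamates in 2,2,2-trifluoroethanol (150 °C, sealed tube, argon) should give 2,5-dimethoxy-3,6-bis[2-(2-methylbut-3-en-2-yl)-1H-indol-3-yl]benzene-1,4-diol F8. Stirring the solution in air should re-oxidise the hydroquinone to 16.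

**Further compounds**

F1 | step 7 | 2,5-dichloro-3-[2-(2-methylbut-3-en-2-yl)-1H-indol-3-yl]cyclohexa-2,5-diene-1,4-dione | C=CC(C)(C)c1[nH]c2ccccc2c1C1=C(Cl)C(=O)C=C(Cl)C1=O
F2 | step 7 | 2,5-dichloro-3,6-bis[2-(2-methylbut-3-en-2-yl)-1H-indol-3-yl]cyclohexa-2,5-diene-1,4-dione | C=CC(C)(C)c1[nH]c2ccccc2c1C1=C(Cl)C(=O)C(c2c(C(C)(C)C=C)[nH]c3ccccc23)=C(Cl)C1=O
F3 | step 7 | 2,5-dihydroxy-3,6-bis[2-(2-methylbut-3-en-2-yl)-1H-indol-3-yl]cyclohexa-2,5-diene-1,4-dione | C=CC(C)(C)c1[nH]c2ccccc2c1C1=C(O)C(=O)C(c2c(C(C)(C)C=C)[nH]c3ccccc23)=C(O)C1=O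
F4 | step 6 | 2-methoxy-1-[2-(2-methylbut-3-en-2-yl)-1H-indol-3-yl]ethan-1-one | COCC(=O)c1c(C(C)(C)C=C)[nH]c2ccccc12
F5 | step 6 | tert-butyl 3-(methoxyacetyl)-2-(2-methylbut-3-en-2-yl)indole-1-carboxylate | COCC(=O)c1c(C(C)(C)C=C)n(C(=O)OC(C)(C)C)c2ccccc12
F6 | step 6 | tert-butyl 3-[(Z)-2-methoxy-1-(trifluoromethylsulfonyloxy)ethenyl]-2-(2-methylbut-3-en-2-yl)indole-1-carboxylate | CO/C=C(/c1c(C(C)(C)C=C)n(C(=O)OC(C)(C)C)c2ccccc12)OS(=O)(=O)C(F)(F)F
F7 | step 8 | di-tert-butyl 3,3'-(2,5-dihydroxy-3,6-dimethoxy-1,4-phenylene)bis[2-(2-methylbut-3-en-2-yl)indole-1-carboxylate] | C=CC(C)(C)c1n(C(=O)OC(C)(C)C)c2ccccc2c1-c1c(OC)c(O)c(-c2c(C(C)(C)C=C)n(C(=O)OC(C)(C)C)c3ccccc23)c(OC)c1O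
F8 | step 8 | 2,5-dimethoxy-3,6-bis[2-(2-methylbut-3-en-2-yl)-1H-indol-3-yl]benzene-1,4-diol | C=CC(C)(C)c1[nH]c2ccccc2c1-c1c(OC)c(O)c(-c2c(C(C)(C)C=C)[nH]c3ccccc23)c(OC)c1O
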